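## The problem

The target is a cyclopent-2-en-1-one with a fully substituted carbinol carbon joined to a thirteen-carbon chain. Numbering used throughout: C1 ketone, C2=C3 alkene, C4 acetoxy carbon, C5 tertiary carbinol, C6 side-chain carbinol. The stereocentres C4 (R), C5 (S) and C6 (S) are contiguous, with the C6 hydroxyl erythro to O5 along the C7–C6–C5–C4 chain.

A synthesis has to attach the chain at a quaternary ring carbon and place three oxygens on C4, C5 and C6 in a defined sense. Only O4 is acylated, although it sits beside a free tertiary and a free secondary hydroxyl. A late acetylation of a triol would therefore have to tell two secondary hydroxyls apart.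

The compound is fragile. The acetate is allylic and γ to the enone carbonyl, the C6 hydroxyl is β to the ketone through C5 (retro-aldol), the acetyl group can migrate from O4 to the cis-disposed O6, and the enone accepts nucleophiles. Strong base, strong acid and zerovalent palladium are thus excluded near the end.

C6 is the natural controlling centre: a C6 hydroxyl on a C4=C5 alkene can steer an oxidant to one face, and the C5 configuration so formed can be passed on to C4. The enabling feature is that acylated O4 and free O5 are trans on neighbouring ring carbons. This is the pattern left when acetate opens a C4–C5 epoxide at C4 from the face opposite the oxirane oxygen. The C6 hydroxyl makes that epoxide a 2,3-epoxy alcohol, a class that carboxylic acids open regioselectively at the carbon remote from the carbinol.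

## Retrosynthesis

**Target 15 to epoxy enone 13 and acetic acid 14.** The C4–O bond to the acetate is cut. Acetylating a triol would need selection between two secondary hydroxyls under conditions that threaten the β-hydroxy ketone. An esterification at C4 with inversion would need the cis-4,5-diol and invites allylic transposition. Epoxide opening instead brings the ester oxygen in as the nucleophile, so the question of which hydroxyl is acylated does not arise. Precursor 13 has no ester, and its C4 configuration is locked to C5 by the oxirane. The forward reaction must attack C4 and not C5, with inversion, and must not add to the enone.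

**Epoxy enone 13 to epoxy ketone 10.** The C2=C3 double bond is taken out. Compound 13 is formally the monoepoxide of a cyclopentadienone, which cannot be made by epoxidising the dienone because such dienones dimerise. The unsaturation is therefore introduced after the oxirane, through silyl enol ether 11 and the transient silyl ether 12. Because C5 is quaternary, ketone 10 can enolise only toward C2, so regiochemistry is not an issue. The forward reaction must dehydrogenate without opening the epoxide and release the C6 hydroxyl afterwards.

**Epoxy ketone 10 to ketal 9.** The ketone is masked as its dioxolane. The ketal is needed earlier for two reasons: it permits the organolithium step, and it leaves the C4=C5 alkene electron-rich enough for a hydroxyl-directed electrophilic epoxidation. The forward hydrolysis must spare the oxirane.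

**Ketal 9 to racemic allylic alcohol 8.** Both C–O bonds of the oxirane are cut. A titanium–tartrate kinetic resolution selects the C6 configuration and sets C4 and C5 relative to it in one operation. An enantioselective addition of the vinyl anion to the aldehyde would be less dependable and would still need a separate directed epoxidation. The price is that at most half of 8 is used. The forward reaction must consume the (S)-carbinol and give the erythro epoxy alcohol.

**Alcohol 8 to bromo ketal 5 and tridecanal 6.** The C5–C6 bond is cut between the ring and the chain. Vinyllithium 7, formed from 5, is an α-ketovinyl anion equivalent. A direct Morita–Baylis–Hillman coupling of 1 with 6 would give the free enone, whose electron-poor alkene does not respond to directed electrophilic epoxidation. The precursors are a seven-carbon ketal and a commercial aldehyde.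

**Bromo ketal 5 to cyclopentenone 1.** Ketal 5 comes from bromo enone 3 and ethylene glycol 4. Bromo enone 3 comes from 1 by bromination and dehydrobromination via dibromide 2. Both are standard operations on cheap materials.

## Roads not taken

**Alternative 1:** The ring is opened at the C1–C5 bond to give keto aldehyde A2, a cis-4,6-disubstituted 2,2-dimethyl-1,3-dioxan-5-one with a 3-oxopropyl arm and the dodecyl group. In the forward key step an N-heterocyclic carbene turns the aldehyde into its acyl-anion equivalent, which adds to the dioxanone carbonyl and closes the five-membered ring to give cis-fused acyloin A1. The carbene would come from a triazolium salt such as 2-(pentafluorophenyl)-6,7-dihydro-5H-pyrrolo[2,1-c][1,2,4]triazol-2-ium tetrafluoroborate with Et3N.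
- Merits: the ring and the quaternary carbinol form in one C–C bond formation. The C5 configuration is dictated by the cis ring fusion, so no reagent control is needed. C4 and C6 can be set in the open chain by aldol chemistry of a dihydroxyacetone equivalent, and no resolution discards material.
- Weak points: A1 is a saturated ketone with O4 and O6 tied in the acetonide. After the key step C2–C3 must still be dehydrogenated, the acetonide removed, and O4 acetylated in preference to O6, so the selective acylation problem returns. Both stereocentres of A2 are α to the ketone and α-oxygenated, and are exposed to epimerisation under the basic carbene conditions. The enolisable aldehyde can also take aldol pathways.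
- Comparison: this road is better on the origin of C5 and on material economy. The chosen plan sets against that an acetate placed by mechanism and no late triol.

**Alternative 2:** The C4–C5 bond is cut as an aldol retron, leading to pyranone A3 from furan oxidation. In the forward key step A3 opens to its Z-configured 4-oxo-2-enal, enolises at C5 and closes the C4–C5 bond under a chelating Lewis acid (ZnCl2 or MgBr2 with a mild amine) to give triol A4.
- Merits: this is the shortest road, probably four or five steps against eight. The enone oxidation level is reached directly, and C6 can come from an asymmetric dihydroxylation.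
- Weak points: C5 is planar in the enol, so both C4 and C5 are formed in one aldol with only C6 and the chelate to control them. Four diastereomers are possible. A4 is a base-sensitive triol that still needs O4-selective acetylation.
- Comparison: in step count this road is clearly better. The chosen plan sets against that a defined origin for each stereocentre (C6 by resolution, C5 by directed epoxidation, C4 by stereospecific inversion) and a regiospecific acetate.

**Alternative 3:** The C4–H bond is cut as a reduction retron, leading to enedione A5, in which C5 is not yet stereogenic. In the forward key step an NADPH-dependent ketoreductase, with glucose dehydrogenase for cofactor recycling, reduces one of the two diastereotopic carbonyls to give carbinol A6, setting C4 and C5 together.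
- Merits: the acetonide leaves O4 as the only free hydroxyl, so acetylation is unambiguous. On this point the road equals the chosen plan. It needs no resolution and passes through no sensitive epoxide.
- Weak points: the enzyme must choose both the carbonyl and the face, and finding one requires screening with no assurance. A5 is a reactive doubly activated alkene with a lipophilic chain, poorly suited to aqueous buffer and open to alkene reduction. After acetylation the acetonide must be removed with acid next to an allylic acetate. A5 itself needs several steps.
- Comparison: this road is better on material economy and on the ordinary nature of the final acylation. The chosen plan sets against that reactions of known scope at every stage and no dependence on a screening outcome.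

Key step: step 8

Remark: ring atoms keep the target numbering (C1 ketone or ketal carbon, C2, C3, C4, C5, side-chain carbinol C6) in all intermediates. Compounds 2 and 8 are racemic. The tartrate rule for kinetic resolution (L-(+)-tartrate consumes the (S)-carbinol and gives the erythro epoxy alcohol) is assumed to hold for the ketal-substituted cyclopentenyl carbinol 8.

## Route

Step 1
Reactants: 1 cyclopent-2-en-1-one
Product: 3 2-bromocyclopent-2-en-1-one, via trans-2,3-dibromocyclopentanone 2 (not isolated)
Conditions: Br2, CH2Cl2, 0 °C; then Et3N, 0 °C to rt
Reagents that add atoms: bromine, BrBr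
Why: Electrophilic anti addition of bromine to the enone gives dibromide 2, and triethylamine then removes the acidic C2 proton with loss of the C3 bromide (dehydrobromination) to leave the α-bromo enone; no stereocentre persists.

Step 2
Reactants: 3 2-bromocyclopent-2-en-1-one; 4 ethylene glycol
Product: 5 6-bromo-1,4-dioxaspiro[4.4]non-6-ene
Conditions: p-toluenesulfonic acid (cat.), benzene, reflux, Dean–Stark trap
Reagents that add atoms: none
Why: Acid-catalysed ketalisation with azeotropic removal of water; the ketal masks the carbonyl for the lithiation and keeps the C4=C5 alkene electron-rich for the later epoxidation.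

Step 3
Reactants: 5 6-bromo-1,4-dioxaspiro[4.4]non-6-ene; 6 tridecanal
Product: 8 rac-1-(1,4-dioxaspiro[4.4]non-6-en-6-yl)tridecan-1-ol, via vinyllithium 7 (not isolated)
Conditions: n-BuLi, THF, −78 °C; then 6, −78 to 0 °C; aq NH4Cl
Reagents that add atoms: none
Why: Bromine–lithium exchange gives the α-ketovinyl anion equivalent 7, which adds to the aldehyde and forms the C5–C6 bond; C6 forms without control, which is accepted because step 4 resolves it.

Step 4
Reactants: 8 rac-1-(1,4-dioxaspiro[4.4]non-6-en-6-yl)tridecan-1-ol
Product: 9 (1S)-1-[(1S,5S)-2,2-(ethylenedioxy)-6-oxabicyclo[3.1.0]hexan-1-yl]tridecan-1-ol (C4–C5 epoxide erythro to the C6 hydroxyl)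
Conditions: Ti(OiPr)4 (0.2 equiv), L-(+)-diisopropyl tartrate (0.3 equiv), tBuOOH (0.45 equiv), 4 Å molecular sieves, CH2Cl2, −20 °C
Reagents that add atoms: tert-butyl hydroperoxide, CC(C)(C)OO
Why: Sharpless kinetic resolution of a secondary allylic alcohol: with L-(+)-tartrate the (S)-carbinol reacts fast and receives oxygen on the face that gives the erythro epoxy alcohol, so C4 and C5 are set relative to C6 while the (R)-alcohol stays behind. 1,2-Allylic strain between the ketal carbon on C5 and the dodecyl group on C6 acts in the same erythro sense, and the substoichiometric oxidant should keep the enantiomeric purity of 9 high.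

Step 5
Reactants: 9 (1S)-1-[(1S,5S)-2,2-(ethylenedioxy)-6-oxabicyclo[3.1.0]hexan-1-yl]tridecan-1-ol
Product: 10 (1S,5S)-1-[(1S)-1-hydroxytridecyl]-6-oxabicyclo[3.1.0]hexan-2-one
Conditions: pyridinium p-toluenesulfonate (cat.), acetone–H2O, 50 °C
Reagents that add atoms: water, O
Why: Acid-catalysed ketal hydrolysis in wet acetone; the oxirane carbon C5 carries the ketal and then the ketone, which disfavours acid-induced C–O ionisation, so the epoxide should survive the buffered acid. No stereocentre is touched.

Step 6
Reactants: 10 (1S,5S)-1-[(1S)-1-hydroxytridecyl]-6-oxabicyclo[3.1.0]hexan-2-one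
Product: 11 trimethyl{[(1S)-1-[(1R,5S)-2-(trimethylsilyloxy)-6-oxabicyclo[3.1.0]hex-2-en-1-yl]tridecyl]oxy}silane (O6 silyl ether and C1–C2 silyl enol ether of 10; the C5 descriptor changes by priority only)
Conditions: LiN(SiMe3)2 (2.3 equiv), Me3SiCl (3 equiv), THF, −78 to 0 °C
Reagents that add atoms: chlorotrimethylsilane, C[Si](C)(C)Cl
Why: Kinetic enolisation with in situ silylation: C5 is quaternary, so only C2 can be deprotonated, and the C6 lithium alkoxide is silylated in the same flask. Low temperature and immediate trapping leave no time for Payne rearrangement of the alkoxide or Favorskii-type opening by the enolate.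

Step 7
Reactants: 11 trimethyl{[(1S)-1-[(1R,5S)-2-(trimethylsilyloxy)-6-oxabicyclo[3.1.0]hex-2-en-1-yl]tridecyl]oxy}silane
Product: 13 (1S,5S)-1-[(1S)-1-hydroxytridecyl]-6-oxabicyclo[3.1.0]hex-3-en-2-one, via O6-trimethylsilyl epoxy enone 12 (not isolated)
Conditions: Pd(OAc)2 (1.05 equiv), MeCN, rt; then citric acid (cat.), MeOH, 0 °C
Reagents that add atoms: none
Why: Saegusa–Ito oxidation: divalent palladium adds to the silyl enol ether, the α-palladio ketone loses hydride from C3, and the C2=C3 enone forms with the oxirane intact, an established way from 2,3-epoxycycloalkanones to 4,5-epoxycycloalk-2-enones. Brief acid-catalysed methanolysis then removes the labile O6 silyl ether; no stereocentre is touched.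

Step 8
Reactants: 13 (1S,5S)-1-[(1S)-1-hydroxytridecyl]-6-oxabicyclo[3.1.0]hex-3-en-2-one; 14 acetic acid
Product: 15 (1R,5S)-5-hydroxy-5-[(1S)-1-hydroxytridecyl]-4-oxocyclopent-2-en-1-yl acetate (CNP0147374.2)
Conditions: AcOH (2 equiv), Ti(OiPr)4 (1.5 equiv), CH2Cl2, 0 °C to rt; aq tartaric acid work-up
Reagents that add atoms: none
Why: Ligand exchange places the C6 alkoxide and acetate on tetravalent titanium, the metal also binds the oxirane oxygen, and acetate attacks C4 from the face opposite the C4–O bond in an SN2 opening. The closest known reaction type is the Ti(OiPr)4-mediated opening of 2,3-epoxy alcohols by carboxylic acids at the carbon remote from the carbinol. No ring closes; one C–O bond forms and the oxirane opens. C4 is the only stereocentre that changes: it is inverted from (S) to (R), so its configuration follows from the epoxide face fixed in step 4, while C5 keeps its oxygen with retention and C6 is untouched. Attack at C4 over C5 is secured because C5 is fully substituted, its rear side is blocked by the side chain, and the chelate aligns the C4–O bond. Direct attack is preferred over allylic transposition because C2 is the electron-rich enone carbon, and any conjugate addition of acetate at C3 is reversible. Ionisation is not expected to compete, since a cation at C4 would be an acyl-substituted allyl cation. Near-neutral conditions avoid deprotonation at C4 and acetyl migration from O4 to O6; the reaction should be stopped once 13 is consumed.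

## Compound list

1 | cyclopent-2-en-1-one | O=C1C=CCC1 | starting material
2 | trans-2,3-dibromocyclopentan-1-one (racemic, one enantiomer drawn) | O=C1CC[C@H](Br)[C@H]1Br | intermediate (not isolated)
3 | 2-bromocyclopent-2-en-1-one | O=C1CCC=C1Br | intermediate
4 | ethylene glycol | OCCO | starting material
5 | 6-bromo-1,4-dioxaspiro[4.4]non-6-ene | BrC1=CCCC12OCCO2 | intermediate
6 | tridecanal | CCCCCCCCCCCCC=O | starting material
7 | (1,4-dioxaspiro[4.4]non-6-en-6-yl)lithium | [Li]C1=CCCC12OCCO2 | intermediate (not isolated)
8 | rac-1-(1,4-dioxaspiro[4.4]non-6-en-6-yl)tridecan-1-ol | CCCCCCCCCCCCC(O)C1=CCCC12OCCO2 | intermediate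
9 | (1S)-1-[(1S,5S)-2,2-(ethylenedioxy)-6-oxabicyclo[3.1.0]hexan-1-yl]tridecan-1-ol | CCCCCCCCCCCC[C@H](O)[C@]12O[C@H]1CCC23OCCO3 | intermediate
10 | (1S,5S)-1-[(1S)-1-hydroxytridecyl]-6-oxabicyclo[3.1.0]hexan-2-one | CCCCCCCCCCCC[C@H](O)[C@]12O[C@H]1CCC2=O | intermediate
11 | trimethyl{[(1S)-1-[(1R,5S)-2-(trimethylsilyloxy)-6-oxabicyclo[3.1.0]hex-2-en-1-yl]tridecyl]oxy}silane | CCCCCCCCCCCC[C@H](O[Si](C)(C)C)[C@]12O[C@H]1CC=C2O[Si](C)(C)C | intermediate
12 | (1R,5S)-1-[(1S)-1-(trimethylsilyloxy)tridecyl]-6-oxabicyclo[3.1.0]hex-3-en-2-one (O6-trimethylsilyl ether of 13) | CCCCCCCCCCCC[C@H](O[Si](C)(C)C)[C@]12O[C@H]1C=CC2=O | intermediate (not isolated)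
13 | (1S,5S)-1-[(1S)-1-hydroxytridecyl]-6-oxabicyclo[3.1.0]hex-3-en-2-one, that is (4S,5S)-4,5-epoxy-5-[(1S)-1-hydroxytridecyl]cyclopent-2-en-1-one | CCCCCCCCCCCC[C@H](O)[C@]12O[C@H]1C=CC2=O | intermediate
14 | acetic acid | CC(=O)O | starting material
15 | (1R,5S)-5-hydroxy-5-[(1S)-1-hydroxytridecyl]-4-oxocyclopent-2-en-1-yl acetate | CCCCCCCCCCCC[C@H](O)[C@@]1(O)C(=O)C=C[C@H]1OC(C)=O | target

## Step count and least certain steps

Total steps: 8. Longest linear sequence: 8 steps, from 1 to 15.

1) Step 8, the key step. Possible failures:
- sluggish SN2 attack at a C4 that is shielded by the cis side chain and deactivated by the enone;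
- binding of titanium to the ketone and the C6 alkoxide instead of the oxirane;
- acetyl migration from O4 to O6, or ester exchange with isopropoxide on long exposure;
- decomposition of the epoxy enone by deprotonation at C4.

The fallback moves the acetolysis to the saturated stage, where the enone-related problems are absent. It sets out from 10 and returns at 15.
- Treating 10 with AcOH and Ti(OiPr)4 in CH2Cl2 should open the oxirane at C4 with inversion and give (1R,2S)-2-hydroxy-2-[(1S)-1-hydroxytridecyl]-3-oxocyclopentyl acetate F1.
- Me3SiOTf and Et3N in CH2Cl2 at 0 °C should silylate both hydroxyls and the enol to give the tris(trimethylsilyl) derivative F2.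
- 2-Iodoxybenzoic acid with 4-methoxypyridine N-oxide in DMSO at rt should dehydrogenate the silyl enol ether without a metal that could ionise the allylic acetate, giving the O5,O6-bis(trimethylsilyl) ether of the target F3.
- Citric acid in MeOH then removes the silyl groups and gives 15.

2) Step 4. Possible failures: slow epoxidation, or poor rate difference between the enantiomers, because the quaternary ketal carbon next to the alkene is bulky and its oxygens may bind titanium; loss of enantiomeric purity of 9 if conversion runs too far.

The fallback separates the two tasks and uses all the material. It sets out from 8 and returns at 9.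
- Dess–Martin periodinane oxidises 8 to 1-(1,4-dioxaspiro[4.4]non-6-en-6-yl)tridecan-1-one F4.
- Corey–Bakshi–Shibata reduction with (R)-1-methyl-3,3-diphenyltetrahydro-1H,3H-pyrrolo[1,2-c][1,3,2]oxazaborole and BH3·SMe2 in toluene at −78 °C, the alkenyl group acting as the large substituent, should give (1S)-1-(1,4-dioxaspiro[4.4]non-6-en-6-yl)tridecan-1-ol F5.
- VO(acac)2 with tBuOOH in CH2Cl2 then epoxidises F5 under hydroxyl direction. For an allylic alcohol with a substituent on the carbinol-bearing alkene carbon, 1,2-allylic strain favours the erythro product, which is 9.
- The (R)-alcohol recovered from step 4 can be fed into the same sequence.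

3) Step 7. Possible failures: the zerovalent palladium and acetic acid released may ionise the allylic C4–O bond of the newly formed vinyl epoxide, leading to opening with net retention or to isomerisation; early loss of the O6 silyl group may slow the oxidation.

The fallback replaces palladium by selenium. It sets out from 11 and returns at 12.
- PhSeCl in CH2Cl2 at −78 °C converts the silyl enol ether into (1R,5S)-3-(phenylselanyl)-1-[(1S)-1-(trimethylsilyloxy)tridecyl]-6-oxabicyclo[3.1.0]hexan-2-one F6.
- H2O2 with pyridine in CH2Cl2 at 0 °C gives the selenoxide, which undergoes syn elimination to 12.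
- 12 is desilylated to 13 as in step 7.

4) Step 5. Possible failures: slow hydrolysis, because the oxocarbenium ion is destabilised by the neighbouring oxirane; opening of the oxirane if the acid is strengthened to compensate.

The fallback changes the protecting group to one that hydrolyses far more readily. It sets out from 3 and returns at 10.
- HC(OMe)3 in MeOH with p-toluenesulfonic acid (cat.) should give 1-bromo-5,5-dimethoxycyclopent-1-ene F7.
- Lithiation with n-BuLi and addition to 6, as in step 3, gives rac-1-(5,5-dimethoxycyclopent-1-en-1-yl)tridecan-1-ol F8.
- Kinetic resolution as in step 4 gives (1S)-1-[(1S,5S)-2,2-dimethoxy-6-oxabicyclo[3.1.0]hexan-1-yl]tridecan-1-ol F9.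
- Oxalic acid on wet silica gel in CH2Cl2 at 0 °C then releases ketone 10.

## Further compounds

F1 | step 8 | (1R,2S)-2-hydroxy-2-[(1S)-1-hydroxytridecyl]-3-oxocyclopentyl acetate | CCCCCCCCCCCC[C@H](O)[C@@]1(O)C(=O)CC[C@H]1OC(C)=O
F2 | step 8 | tris(trimethylsilyl) derivative of F1 (O5 and O6 silyl ethers, C1–C2 silyl enol ether) | CCCCCCCCCCCC[C@H](O[Si](C)(C)C)[C@@]1(O[Si](C)(C)C)C(O[Si](C)(C)C)=CC[C@H]1OC(C)=O
F3 | step 8 | O5,O6-bis(trimethylsilyl) ether of 15 | CCCCCCCCCCCC[C@H](O[Si](C)(C)C)[C@@]1(O[Si](C)(C)C)C(=O)C=C[C@H]1OC(C)=O
F4 | step 4 | 1-(1,4-dioxaspiro[4.4]non-6-en-6-yl)tridecan-1-one | CCCCCCCCCCCCC(=O)C1=CCCC12OCCO2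
F5 | step 4 | (1S)-1-(1,4-dioxaspiro[4.4]non-6-en-6-yl)tridecan-1-ol | CCCCCCCCCCCC[C@H](O)C1=CCCC12OCCO2
F6 | step 7 | (1R,5S)-3-(phenylselanyl)-1-[(1S)-1-(trimethylsilyloxy)tridecyl]-6-oxabicyclo[3.1.0]hexan-2-one (selenide carbon as a mixture) | CCCCCCCCCCCC[C@H](O[Si](C)(C)C)[C@]12O[C@H]1CC([Se]c3ccccc3)C2=O
F7 | step 5 | 1-bromo-5,5-dimethoxycyclopent-1-ene | COC1(OC)CCC=C1Br
F8 | step 5 | rac-1-(5,5-dimethoxycyclopent-1-en-1-yl)tridecan-1-ol | CCCCCCCCCCCCC(O)C1=CCCC1(OC)OC
F9 | step 5 | (1S)-1-[(1S,5S)-2,2-dimethoxy-6-oxabicyclo[3.1.0]hexan-1-yl]tridecan-1-ol | CCCCCCCCCCCC[C@H](O)[C@]12O[C@H]1CCC2(OC)OC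
A1 | alternative 1 | cis-fused 4-dodecyl-4a-hydroxy-2,2-dimethylhexahydrocyclopenta[d][1,3]dioxin-5-one (O4,O6-isopropylidene 2,3-dihydro-4-deacetyl target) | CCCCCCCCCCCC[C@@H]1OC(C)(C)O[C@@H]2CCC(=O)[C@]12O
A2 | alternative 1 | 3-(cis-6-dodecyl-2,2-dimethyl-5-oxo-1,3-dioxan-4-yl)propanal | CCCCCCCCCCCC[C@@H]1OC(C)(C)O[C@H](CCC=O)C1=O
A3 | alternative 2 | 6-hydroxy-2-[(1S)-1-hydroxytridecyl]-2H-pyran-3(6H)-one (ring carbons as mixtures) | CCCCCCCCCCCC[C@H](O)C1OC(O)C=CC1=O
A4 | alternative 2 | (4R,5S)-4,5-dihydroxy-5-[(1S)-1-hydroxytridecyl]cyclopent-2-en-1-one | CCCCCCCCCCCC[C@H](O)[C@@]1(O)C(=O)C=C[C@H]1O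
A5 | alternative 3 | (4S)-4-dodecyl-2,2-dimethyl-1,3-dioxaspiro[4.4]non-7-ene-6,9-dione | CCCCCCCCCCCC[C@@H]1OC(C)(C)OC12C(=O)C=CC2=O
A6 | alternative 3 | 4-dodecyl-9-hydroxy-2,2-dimethyl-1,3-dioxaspiro[4.4]non-7-en-6-one (O5,O6-isopropylidene 4-deacetyl target) | CCCCCCCCCCCC[C@@H]1OC(C)(C)O[C@@]12C(=O)C=C[C@H]2O
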